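**Retrosynthetic overview**
- The only ring to build is the lactone. It is closed late by joining the C9' alcohol oxygen to the C9 carboxyl carbon of an open, 8–8'-linked seco-lignan. This is the same O–C9 bond that closes when a seco-lignan becomes a lignan lactone in the biosynthesis.
- C3 (C8) is left to thermodynamic control: base epimerisation of the lactone gives the trans isomer. Only C4 (C8') has to be set absolutely.
- The C8–C8' bond is made in one step by oxidative heterocoupling of two different C6–C3 enolates, the laboratory counterpart of the oxidative 8–8' coupling of phenylpropanoid units. One partner is a syringylpropanoyl imide of (S)-4-benzyloxazolidin-2-one, which sets C8' and is later reduced to the C9' alcohol. The other is tert-butyl 3-(3,4,5-trimethoxyphenyl)propanoate, whose carbonyl becomes the lactone C=O. This choice also fixes which aryl group sits next to the carbonyl.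
- The imide comes from sinapic acid (hydrogenation, silylation of the phenol, N-acylation). The ester comes from commercial 3-(3,4,5-trimethoxyphenyl)propanoic acid.
- Ring order: both arenes are bought; the lactone closes in step 6; epimerisation and release of the phenol follow in step 7.

Assumption: the SMILES is read as (3R,4R)-4-(4-hydroxy-3,5-dimethoxybenzyl)-3-(3,4,5-trimethoxybenzyl)dihydrofuran-2(3H)-one (trans). Lignan locants C7–C9 denote the trimethoxyphenyl C6–C3 unit and C7'–C9' the syringyl unit.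

**Route**

Step 1
Reactants: 1 sinapic acid, (E)-3-(4-hydroxy-3,5-dimethoxyphenyl)prop-2-enoic acid
Product: 2 3-(4-hydroxy-3,5-dimethoxyphenyl)propanoic acid
Conditions: H2 (1 atm), Pd/C (10 wt%), MeOH, rt
Reagents that add atoms: none
Why: Heterogeneous catalytic hydrogenation saturates the cinnamic C=C bond while arene, acid and phenol are untouched, and no stereocentre is formed.

Step 2
Reactants: 2 3-(4-hydroxy-3,5-dimethoxyphenyl)propanoic acid
Product: 4 3-[4-(tert-butyldimethylsilyloxy)-3,5-dimethoxyphenyl]propanoic acid, via bis-silyl compound 3 (not isolated)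
Conditions: TBSCl (2.5 equiv), imidazole (5 equiv), DMF, rt; then AcOH/THF/H2O (3:1:1), rt
Reagents that add atoms: tert-butyldimethylsilyl chloride (TBSCl), CC(C)(C)[Si](C)(C)Cl
Why: Silyl protection (TBSCl/imidazole) caps phenol and acid, and the much more labile silyl ester is then hydrolysed selectively by mild aqueous acid, leaving the aryl silyl ether that masks the oxidisable phenol for the enolate chemistry; no stereocentre is formed.

Step 3
Reactants: 4 3-[4-(tert-butyldimethylsilyloxy)-3,5-dimethoxyphenyl]propanoic acid; 5 (4S)-4-benzyl-1,3-oxazolidin-2-one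
Product: 7 (4S)-4-benzyl-3-{3-[4-(tert-butyldimethylsilyloxy)-3,5-dimethoxyphenyl]propanoyl}-1,3-oxazolidin-2-one, via mixed pivalic anhydride 6 (not isolated)
Conditions: PivCl (1.1 equiv), Et3N (2.5 equiv), THF, −20 °C; then LiCl (1.1 equiv), 5 (1.05 equiv), −20 °C → rt
Reagents that add atoms: none
Why: N-acylation of the oxazolidinone through the mixed pivalic anhydride (LiCl/Et3N protocol) gives the Evans imide because the hindered pivaloyl carbonyl is not attacked, and the auxiliary stereocentre is carried in unchanged.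

Step 4
Reactants: 8 3-(3,4,5-trimethoxyphenyl)propanoic acid
Product: 9 tert-butyl 3-(3,4,5-trimethoxyphenyl)propanoate
Conditions: Cl3CC(=NH)OtBu (2 equiv), BF3·OEt2 (5 mol%), CH2Cl2/cyclohexane, rt
Reagents that add atoms: tert-butyl 2,2,2-trichloroacetimidate, CC(C)(C)OC(=N)C(Cl)(Cl)Cl
Why: Acid-catalysed O-alkylation of the carboxylic acid by the trichloroacetimidate (tert-butyl transfer esterification) gives a tert-butyl ester that resists Claisen condensation and later survives LiBH4; no stereocentre is formed.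

Step 5
Reactants: 7 (4S)-4-benzyl-3-{3-[4-(tert-butyldimethylsilyloxy)-3,5-dimethoxyphenyl]propanoyl}-1,3-oxazolidin-2-one (1.0 equiv); 9 tert-butyl 3-(3,4,5-trimethoxyphenyl)propanoate (1.5 equiv)
Product: 12 tert-butyl (2RS,3R)-4-[(4S)-4-benzyl-2-oxo-1,3-oxazolidin-3-yl]-3-[4-(tert-butyldimethylsilyloxy)-3,5-dimethoxybenzyl]-4-oxo-2-(3,4,5-trimethoxybenzyl)butanoate (C2 epimer mixture), via imide lithium Z-enolate 10 (not isolated), via ester lithium enolate 11 (not isolated)
Conditions: LiN(iPr)2 (2.6 equiv), THF, −78 °C, 30 min; then copper bis(2-ethylhexanoate), Cu(O2CCH(Et)Bu)2 (2.6 equiv), −78 °C → rt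
Reagents that add atoms: none
Why: Intermolecular oxidative enolate heterocoupling (single-electron oxidation of the mixed lithium enolates by divalent copper) forms the C8–C8' bond, and the chelated Z-enolate of the imide reacts on the face opposite the auxiliary benzyl group so that C3 of the succinate (the future lactone C4) is R, while the ester-side centre C2 forms as a mixture that step 7 corrects.

Step 6
Reactants: 12 tert-butyl (2RS,3R)-4-[(4S)-4-benzyl-2-oxo-1,3-oxazolidin-3-yl]-3-[4-(tert-butyldimethylsilyloxy)-3,5-dimethoxybenzyl]-4-oxo-2-(3,4,5-trimethoxybenzyl)butanoate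
Product: 14 (3RS,4R)-4-[4-(tert-butyldimethylsilyloxy)-3,5-dimethoxybenzyl]-3-(3,4,5-trimethoxybenzyl)dihydrofuran-2(3H)-one (C3 epimer mixture), via hydroxy ester 13 (not isolated)
Conditions: LiBH4 (1.5 equiv), H2O (1.5 equiv), Et2O/THF, 0 °C; aq. NH4Cl work-up; then TsOH·H2O (10 mol%), toluene, 70 °C
Reagents that add atoms: none
Why: Chemoselective hydride reduction of the activated imide carbonyl (reductive removal of the Evans auxiliary) gives the primary alcohol while the hindered tert-butyl ester survives, and acid-catalysed lactonisation (intramolecular transesterification) then closes the five-membered ring without touching the R centre from step 5, which becomes C4.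

Step 7
Reactants: 14 (3RS,4R)-4-[4-(tert-butyldimethylsilyloxy)-3,5-dimethoxybenzyl]-3-(3,4,5-trimethoxybenzyl)dihydrofuran-2(3H)-one
Product: 16 (3R,4R)-4-(4-hydroxy-3,5-dimethoxybenzyl)-3-(3,4,5-trimethoxybenzyl)dihydrofuran-2(3H)-one, via trans silyl ether 15 (not isolated)
Conditions: DBU (1.5 equiv), toluene, 80 °C; then Bu4NF (1.5 equiv), AcOH (3 equiv), THF, 0 °C → rt
Reagents that add atoms: none
Why: Base-mediated epimerisation through the lactone enolate equilibrates C3 to the thermodynamically favoured trans arrangement, which is 3R relative to the fixed 4R centre, and buffered fluoride desilylation then frees the phenol without opening the lactone.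

**Compound list**
1 | sinapic acid, (E)-3-(4-hydroxy-3,5-dimethoxyphenyl)prop-2-enoic acid | COc1cc(/C=C/C(=O)O)cc(OC)c1O | starting material
2 | 3-(4-hydroxy-3,5-dimethoxyphenyl)propanoic acid | COc1cc(CCC(=O)O)cc(OC)c1O | intermediate
3 | tert-butyldimethylsilyl 3-[4-(tert-butyldimethylsilyloxy)-3,5-dimethoxyphenyl]propanoate (formed in the flask in step 2) | COc1cc(CCC(=O)O[Si](C)(C)C(C)(C)C)cc(OC)c1O[Si](C)(C)C(C)(C)C | intermediate
4 | 3-[4-(tert-butyldimethylsilyloxy)-3,5-dimethoxyphenyl]propanoic acid | COc1cc(CCC(=O)O)cc(OC)c1O[Si](C)(C)C(C)(C)C | intermediate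
5 | (4S)-4-benzyl-1,3-oxazolidin-2-one | O=C1N[C@@H](Cc2ccccc2)CO1 | starting material
6 | 3-[4-(tert-butyldimethylsilyloxy)-3,5-dimethoxyphenyl]propanoic pivalic anhydride (formed in the flask in step 3) | COc1cc(CCC(=O)OC(=O)C(C)(C)C)cc(OC)c1O[Si](C)(C)C(C)(C)C | intermediate
7 | (4S)-4-benzyl-3-{3-[4-(tert-butyldimethylsilyloxy)-3,5-dimethoxyphenyl]propanoyl}-1,3-oxazolidin-2-one | COc1cc(CCC(=O)N2[C@@H](Cc3ccccc3)COC2=O)cc(OC)c1O[Si](C)(C)C(C)(C)C | intermediate
8 | 3-(3,4,5-trimethoxyphenyl)propanoic acid | COc1cc(CCC(=O)O)cc(OC)c1OC | starting material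
9 | tert-butyl 3-(3,4,5-trimethoxyphenyl)propanoate | COc1cc(CCC(=O)OC(C)(C)C)cc(OC)c1OC | intermediate
10 | lithium (Z)-enolate of imide 7 (formed in the flask in step 5) | [Li+].[O-]/C(=C\Cc1cc(OC)c(O[Si](C)(C)C(C)(C)C)c(OC)c1)N1[C@@H](Cc2ccccc2)COC1=O | intermediate
11 | lithium enolate of ester 9 (formed in the flask in step 5) | [Li+].[O-]C(OC(C)(C)C)=CCc1cc(OC)c(OC)c(OC)c1 | intermediate
12 | tert-butyl (2RS,3R)-4-[(4S)-4-benzyl-2-oxo-1,3-oxazolidin-3-yl]-3-[4-(tert-butyldimethylsilyloxy)-3,5-dimethoxybenzyl]-4-oxo-2-(3,4,5-trimethoxybenzyl)butanoate | COc1cc(CC(C(=O)OC(C)(C)C)[C@@H](Cc2cc(OC)c(O[Si](C)(C)C(C)(C)C)c(OC)c2)C(=O)N2[C@@H](Cc3ccccc3)COC2=O)cc(OC)c1OC | intermediate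
13 | tert-butyl (2RS,3R)-3-[4-(tert-butyldimethylsilyloxy)-3,5-dimethoxybenzyl]-4-hydroxy-2-(3,4,5-trimethoxybenzyl)butanoate (formed in the flask in step 6) | COc1cc(CC(C(=O)OC(C)(C)C)[C@H](CO)Cc2cc(OC)c(O[Si](C)(C)C(C)(C)C)c(OC)c2)cc(OC)c1OC | intermediate
14 | (3RS,4R)-4-[4-(tert-butyldimethylsilyloxy)-3,5-dimethoxybenzyl]-3-(3,4,5-trimethoxybenzyl)dihydrofuran-2(3H)-one | COc1cc(C[C@H]2COC(=O)C2Cc2cc(OC)c(OC)c(OC)c2)cc(OC)c1O[Si](C)(C)C(C)(C)C | intermediate
15 | (3R,4R)-4-[4-(tert-butyldimethylsilyloxy)-3,5-dimethoxybenzyl]-3-(3,4,5-trimethoxybenzyl)dihydrofuran-2(3H)-one (formed in the flask in step 7) | COc1cc(C[C@H]2COC(=O)[C@@H]2Cc2cc(OC)c(OC)c(OC)c2)cc(OC)c1O[Si](C)(C)C(C)(C)C | intermediate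
16 | (3R,4R)-4-(4-hydroxy-3,5-dimethoxybenzyl)-3-(3,4,5-trimethoxybenzyl)dihydrofuran-2(3H)-one | COc1cc(C[C@H]2COC(=O)[C@@H]2Cc2cc(OC)c(OC)c(OC)c2)cc(OC)c1O | target

**Step count**
Total: 7 steps. Longest linear sequence: 6 steps (1 → 2 → 4 → 7 → 12 → 14 → 16); step 4 is a one-step side branch.

**Steps most likely to fail, with fallbacks**

Step 5 (oxidative heterocoupling). The cross-coupled product competes with the two homodimers, so a modest yield of 12 is expected even with 9 in excess. The C2 ratio does not matter. If the cross-coupling fails, the same C8–C8' bond is made by a polar alkylation that sets out from 9 and comes back at 12. Enolate 11 (from 9 and LiN(iPr)2, THF, −78 °C) is hydroxylated with 2-(phenylsulfonyl)-3-phenyloxaziridine to racemic tert-butyl 2-hydroxy-3-(3,4,5-trimethoxyphenyl)propanoate F1. Tf2O and 2,6-lutidine in CH2Cl2 at −78 °C convert it into racemic tert-butyl 3-(3,4,5-trimethoxyphenyl)-2-[(trifluoromethylsulfonyl)oxy]propanoate F2. Enolate 10 (from 7 and LiN(iPr)2) then displaces the triflate in an SN2 alkylation with the same facial control by the auxiliary, giving 12 as a C2 epimer mixture that the route tolerates.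

Step 6 (reduction and lactonisation). The imide is hindered, so LiBH4 may open the oxazolidinone ring instead, and any lactone formed early from the alkoxide can be reduced further to the diol. The fallback sets out from 12 and comes back at 13. LiSEt in THF at 0 °C transfers the acyl group from the auxiliary to sulfur, giving tert-butyl (2RS,3R)-3-[4-(tert-butyldimethylsilyloxy)-3,5-dimethoxybenzyl]-4-(ethylsulfanyl)-4-oxo-2-(3,4,5-trimethoxybenzyl)butanoate F3. NaBH4 in EtOH then reduces only the thioester to the alcohol 13, which is lactonised with TsOH·H2O as in step 6.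

Step 7 (epimerisation and desilylation). The equilibrium may leave a few percent of the cis lactone that is hard to separate. The fallback sets C3 by substrate-controlled alkylation instead; it sets out from 7 and comes back at 15.
- Enolate 10 (from 7 and LiN(iPr)2) is alkylated with tert-butyl bromoacetate to tert-butyl (3R)-4-[(4S)-4-benzyl-2-oxo-1,3-oxazolidin-3-yl]-3-[4-(tert-butyldimethylsilyloxy)-3,5-dimethoxybenzyl]-4-oxobutanoate F4.
- LiBH4 reduces the imide to tert-butyl (3R)-3-[4-(tert-butyldimethylsilyloxy)-3,5-dimethoxybenzyl]-4-hydroxybutanoate F5.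
- TsOH·H2O closes it to (4R)-4-[4-(tert-butyldimethylsilyloxy)-3,5-dimethoxybenzyl]dihydrofuran-2(3H)-one F6.
- LiN(iPr)2 at −78 °C gives the lithium enolate of that lactone F7, which is benzylated with 3,4,5-trimethoxybenzyl bromide anti to the C4 substituent to give 15.
- 15 is desilylated with Bu4NF/AcOH as in the second half of step 7.

**Further compounds**
F1 | step 5 | tert-butyl 2-hydroxy-3-(3,4,5-trimethoxyphenyl)propanoate (racemic) | COc1cc(CC(O)C(=O)OC(C)(C)C)cc(OC)c1OC
F2 | step 5 | tert-butyl 3-(3,4,5-trimethoxyphenyl)-2-[(trifluoromethylsulfonyl)oxy]propanoate (racemic) | COc1cc(CC(OS(=O)(=O)C(F)(F)F)C(=O)OC(C)(C)C)cc(OC)c1OC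
F3 | step 6 | tert-butyl (2RS,3R)-3-[4-(tert-butyldimethylsilyloxy)-3,5-dimethoxybenzyl]-4-(ethylsulfanyl)-4-oxo-2-(3,4,5-trimethoxybenzyl)butanoate | COc1cc(CC(C(=O)OC(C)(C)C)[C@@H](Cc2cc(OC)c(O[Si](C)(C)C(C)(C)C)c(OC)c2)C(=O)SCC)cc(OC)c1OC
F4 | step 7 | tert-butyl (3R)-4-[(4S)-4-benzyl-2-oxo-1,3-oxazolidin-3-yl]-3-[4-(tert-butyldimethylsilyloxy)-3,5-dimethoxybenzyl]-4-oxobutanoate | CC(C)(C)OC(=O)C[C@@H](Cc1cc(OC)c(O[Si](C)(C)C(C)(C)C)c(OC)c1)C(=O)N1[C@@H](Cc2ccccc2)COC1=O
F5 | step 7 | tert-butyl (3R)-3-[4-(tert-butyldimethylsilyloxy)-3,5-dimethoxybenzyl]-4-hydroxybutanoate | CC(C)(C)OC(=O)C[C@H](CO)Cc1cc(OC)c(O[Si](C)(C)C(C)(C)C)c(OC)c1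
F6 | step 7 | (4R)-4-[4-(tert-butyldimethylsilyloxy)-3,5-dimethoxybenzyl]dihydrofuran-2(3H)-one | O=C1C[C@@H](Cc2cc(OC)c(O[Si](C)(C)C(C)(C)C)c(OC)c2)CO1
F7 | step 7 | lithium enolate of (4R)-4-[4-(tert-butyldimethylsilyloxy)-3,5-dimethoxybenzyl]dihydrofuran-2(3H)-one | [Li+].[O-]C1=C[C@@H](Cc2cc(OC)c(O[Si](C)(C)C(C)(C)C)c(OC)c2)CO1
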